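**Retrosynthetic overview**

- Feature: in the oxepane ring (O1, C2, C3, C4, C5, C6, C7) the fully substituted C2 (O1, CH3, side chain C1'–C9') and the acetoxy carbon C3 are adjacent, with the C3 oxygen cis to the C2 methyl group. A lactate ester tied back through O1–C7 can therefore deliver both centres and the ring in one [3,3] shift.
- Key disconnection: C2–C3, by Ireland–Claisen ring transposition of a 7-(Z-alkoxyvinyl)-3-methyl-1,4-dioxepan-2-one (temporary ring) to a 2,3,6,7-tetrahydrooxepine-2-carboxylic acid (the only ring of the target).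
- Lactone: (S)-solketal and a lactate triflate give the ether; Felkin–Anh addition of a lithium (4-methoxybenzyloxy)acetylide sets the carbinol centre, Lindlar reduction the Z enol ether, Yamaguchi lactonisation the ring.
- After the shift: CO2H to C1' aldehyde, Wittig union with the C2'–C9' ylide (C4', C5' from a Z-crotylboration), diimide, C6 silyl ether to ketone to E-alkylidene ester, then PMB removal, reduction, acetylation, desilylation.
- Ring order: dioxepanone (step 9), then oxepene (step 10).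

Key step: step 10

Remark: lactone C3 (the lactate carbon) loses its configuration in the ketene acetal and lactone C6 ends as the ketone carbon, so both are free. The route carries 3R (from SN2 etherification) and 6S (silyl ether trans to the alkenyl group). This is the epimer that Felkin–Anh addition gives and that keeps the silyl ether away from the Z-alkoxy group in the boat.

Abbreviations: PMB = 4-methoxybenzyl, TES = triethylsilyl, TBS = tert-butyldimethylsilyl, Ipc = isopinocampheyl.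

**Route**

Step 1
Reactants: 1 [(4S)-2,2-dimethyl-1,3-dioxolan-4-yl]methanol ((S)-solketal); 2 ethyl (2S)-2-[(trifluoromethylsulfonyl)oxy]propanoate
Product: 3 ethyl (2R)-2-{[(4S)-2,2-dimethyl-1,3-dioxolan-4-yl]methoxy}propanoate
Conditions: NaH, THF, 0 °C; then 2, −40 → 0 °C
Reagents that add atoms: none
Why: Williamson etherification in which the sodium alkoxide of 1 displaces the carbonyl-activated secondary triflate by SN2 with inversion (2R); this centre is erased in step 10, so partial epimerisation would be harmless.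

Step 2
Reactants: 3 ethyl (2R)-2-{[(4S)-2,2-dimethyl-1,3-dioxolan-4-yl]methoxy}propanoate
Product: 4 ethyl (2R)-2-[(2R)-2,3-dihydroxypropoxy]propanoate
Conditions: CSA (cat.), EtOH, 23 °C; Et3N quench
Reagents that add atoms: none
Why: Acid-catalysed transketalisation to ethanol frees the diol, and ethanol as solvent keeps the ethyl ester intact and disfavours closure of the secondary hydroxyl group onto it.

Step 3
Reactants: 4 ethyl (2R)-2-[(2R)-2,3-dihydroxypropoxy]propanoate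
Product: 5 ethyl (2R)-2-{[(2S)-2,3-bis(triethylsilyloxy)propyl]oxy}propanoate
Conditions: Et3SiCl, imidazole, DMAP (cat.), CH2Cl2, 0 → 23 °C
Reagents that add atoms: chlorotriethylsilane, CC[Si](Cl)(CC)CC
Why: Standard silylation of both hydroxyl groups; TES is chosen so that the primary ether can be oxidised directly and the secondary one can later be removed beside a TBS ether.

Step 4
Reactants: 5 ethyl (2R)-2-{[(2S)-2,3-bis(triethylsilyloxy)propyl]oxy}propanoate
Product: 6 ethyl (2R)-2-{[(2S)-3-oxo-2-(triethylsilyloxy)propyl]oxy}propanoate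
Conditions: (COCl)2, DMSO, CH2Cl2, −78 → −40 °C; Et3N, −78 → 0 °C
Reagents that add atoms: none
Why: Swern oxidation in which the chlorosulfonium salt cleaves and oxidises the primary TES ether while the secondary TES ether is inert, giving the α-silyloxy aldehyde without a separate deprotection.

Step 5
Reactants: 7 4-methoxybenzyl alcohol; 8 trichloroethylene
Product: 9 1-({[(E)-1,2-dichloroethenyl]oxy}methyl)-4-methoxybenzene
Conditions: KH, THF, 0 °C; then 8, 23 °C
Reagents that add atoms: none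
Why: Base-mediated dehydrochlorination of trichloroethylene to dichloroacetylene and trans addition of the alkoxide give the (E)-1,2-dichlorovinyl ether, a storable precursor of the alkoxyacetylide.

Step 6
Reactants: 9 1-({[(E)-1,2-dichloroethenyl]oxy}methyl)-4-methoxybenzene; 6 ethyl (2R)-2-{[(2S)-3-oxo-2-(triethylsilyloxy)propyl]oxy}propanoate
Product: 11 ethyl (2R)-2-{[(2S,3R)-3-hydroxy-5-[(4-methoxybenzyl)oxy]-2-(triethylsilyloxy)pent-4-yn-1-yl]oxy}propanoate, via lithium alkoxyacetylide 10 (not isolated)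
Conditions: 9, n-BuLi (2 equiv), THF, −78 → −40 °C; then 6, −78 °C; AcOH, −78 °C
Reagents that add atoms: none
Why: Elimination and chlorine–lithium exchange convert 9 into the acetylide, whose 1,2-addition to the α-silyloxy aldehyde should follow the polar Felkin–Anh model (attack anti to the C–OSi bond) and give mainly the 2,3-anti carbinol (3R), the minor epimer being removed by chromatography and the cold quench preventing 1,2-silyl migration.

Step 7
Reactants: 11 ethyl (2R)-2-{[(2S,3R)-3-hydroxy-5-[(4-methoxybenzyl)oxy]-2-(triethylsilyloxy)pent-4-yn-1-yl]oxy}propanoate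
Product: 12 ethyl (2R)-2-{[(2S,3R,4Z)-3-hydroxy-5-[(4-methoxybenzyl)oxy]-2-(triethylsilyloxy)pent-4-en-1-yl]oxy}propanoate
Conditions: H2 (1 atm), Pd/CaCO3 poisoned with Pb(OAc)2 (Lindlar catalyst), quinoline, EtOAc, 23 °C
Reagents that add atoms: none
Why: Lindlar semihydrogenation adds H2 syn to the ynol ether and stops at the Z enol ether, leaving the PMB ether and the ester untouched.

Step 8
Reactants: 12 ethyl (2R)-2-{[(2S,3R,4Z)-3-hydroxy-5-[(4-methoxybenzyl)oxy]-2-(triethylsilyloxy)pent-4-en-1-yl]oxy}propanoate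
Product: 13 lithium (2R)-2-{[(2S,3R,4Z)-3-hydroxy-5-[(4-methoxybenzyl)oxy]-2-(triethylsilyloxy)pent-4-en-1-yl]oxy}propanoate
Conditions: LiOH (1.05 equiv), THF/H2O, 0 °C; freeze-dried
Reagents that add atoms: lithium hydroxide, [Li+].[OH-]
Why: Saponification of the activated α-alkoxy ester at 0 °C; isolation as the lithium salt keeps the acid-labile γ-hydroxy enol ether away from any acid.

Step 9
Reactants: 13 lithium (2R)-2-{[(2S,3R,4Z)-3-hydroxy-5-[(4-methoxybenzyl)oxy]-2-(triethylsilyloxy)pent-4-en-1-yl]oxy}propanoate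
Product: 15 (3R,6S,7R)-7-{(Z)-2-[(4-methoxybenzyl)oxy]ethenyl}-3-methyl-6-(triethylsilyloxy)-1,4-dioxepan-2-one, via mixed anhydride 14 (not isolated)
Conditions: 2,4,6-Cl3C6H2COCl, THF, 23 °C; then slow addition to DMAP, toluene, 50 °C (2 mM); chromatography on Et3N-treated silica
Reagents that add atoms: none
Why: Yamaguchi lactonisation in which the allylic hydroxyl group attacks the mixed anhydride under high dilution, the chain oxygen and the substituents favouring seven-membered closure; no stereocentre is touched.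

Step 10
Reactants: 15 (3R,6S,7R)-7-{(Z)-2-[(4-methoxybenzyl)oxy]ethenyl}-3-methyl-6-(triethylsilyloxy)-1,4-dioxepan-2-one
Product: 18 (2R,3R,6R)-3-[(4-methoxybenzyl)oxy]-2-methyl-6-(triethylsilyloxy)-2,3,6,7-tetrahydrooxepine-2-carboxylic acid, via silyl ketene acetal 16 (not isolated), via trimethylsilyl ester 17 (not isolated)
Conditions: LiN(SiMe3)2, Me3SiCl/Et3N, THF, −78 → 23 °C; then toluene, 80 °C; aq. NaH2PO4
Reagents that add atoms: none
Why: LiN(SiMe3)2 removes the only acidic proton (lactone C3–H) in the presence of Me3SiCl, and the ring holds the ketene acetal 16 with O4 cis to O1, so that one ketene-acetal geometry enters a concerted, suprafacial [3,3]-sigmatropic shift in which lactone C3 bonds to the OPMB-bearing vinyl carbon while the C7–O1 bond breaks (Ireland–Claisen rearrangement). The closest known reaction type is the Ireland–Claisen ring transposition of silyl ketene acetals of lactones that carry an alkenyl group on the carbinol carbon, including 6-alkenyl-1,4-dioxan-2-ones, together with ester-enolate Claisen shifts onto the enol-ether termini of glycals. The oxepene ring is closed by this sigmatropic transposition: the new C2–C3 bond (target numbering) joins the ketene-acetal carbon to the vinyl terminus across the three-atom tether O4–C5–C6, which bridges the six-centre array and allows only a boat transition state, so no ionic or radical closure is involved. C2 is set by the 7R carbinol centre, because the ketene acetal can reach the allyl unit only on the face from which O1 departs, and C3 is set by the Z enol-ether geometry read through that boat, which places OPMB cis to the C2 methyl group. The step needs the concerted shift to outrun ionisation of the vinylogous acylal and to tolerate 1,3-allylic strain between the Z-alkoxy group and C6; the donor alkoxy group on the allyl terminus, the base-buffered medium and the 6S silyloxy group, which points away from the enol ether, are there to secure this.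

Step 11
Reactants: 18 (2R,3R,6R)-3-[(4-methoxybenzyl)oxy]-2-methyl-6-(triethylsilyloxy)-2,3,6,7-tetrahydrooxepine-2-carboxylic acid
Product: 19 [(2S,3R,6R)-3-[(4-methoxybenzyl)oxy]-2-methyl-6-(triethylsilyloxy)-2,3,6,7-tetrahydrooxepin-2-yl]methanol
Conditions: LiAlH4, THF, 0 → 23 °C
Reagents that add atoms: none
Why: Hydride reduction of the hindered α-alkoxy acid to the primary alcohol; silyl and PMB ethers and the isolated alkene are inert to LiAlH4.

Step 12
Reactants: 19 [(2S,3R,6R)-3-[(4-methoxybenzyl)oxy]-2-methyl-6-(triethylsilyloxy)-2,3,6,7-tetrahydrooxepin-2-yl]methanol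
Product: 20 (2R,3R,6R)-3-[(4-methoxybenzyl)oxy]-2-methyl-6-(triethylsilyloxy)-2,3,6,7-tetrahydrooxepine-2-carbaldehyde
Conditions: Dess–Martin periodinane, NaHCO3, CH2Cl2, 23 °C
Reagents that add atoms: none
Why: Buffered Dess–Martin oxidation gives the aldehyde, which has no α-hydrogen and so cannot epimerise at C2.

Step 13
Reactants: 21 4-methylpent-3-en-1-ol
Product: 22 4-methylpent-3-enal
Conditions: Dess–Martin periodinane, NaHCO3, CH2Cl2, 0 → 23 °C; used as a solution
Reagents that add atoms: none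
Why: Dess–Martin oxidation under base-free conditions avoids migration of the β,γ-double bond into conjugation.

Step 14
Reactants: 22 4-methylpent-3-enal; 23 (Z)-but-2-ene
Product: 26 (3R,4R)-3,7-dimethylocta-1,6-dien-4-ol, via crotylborane 24 (not isolated), via borinate 25 (not isolated)
Conditions: 23, KOtBu, n-BuLi, THF, −78 → −45 °C; (−)-Ipc2BOMe [from (+)-α-pinene], −78 °C; BF3·OEt2; 22, −78 °C; NaOH, H2O2
Reagents that add atoms: none
Why: Brown crotylboration through a closed chair transition state, in which the Z crotyl geometry gives the syn 3,4-relationship and the Ipc groups derived from (+)-α-pinene select the aldehyde face that gives 3R,4R.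

Step 15
Reactants: 26 (3R,4R)-3,7-dimethylocta-1,6-dien-4-ol
Product: 27 tert-butyl{[(3R,4R)-3,7-dimethylocta-1,6-dien-4-yl]oxy}dimethylsilane
Conditions: TBSOTf, 2,6-lutidine, CH2Cl2, −78 → 0 °C
Reagents that add atoms: tert-butyldimethylsilyl trifluoromethanesulfonate, CC(C)(C)[Si](C)(C)OS(=O)(=O)C(F)(F)F
Why: Silylation of the hindered secondary alcohol with the silyl triflate.

Step 16
Reactants: 27 tert-butyl{[(3R,4R)-3,7-dimethylocta-1,6-dien-4-yl]oxy}dimethylsilane
Product: 29 (3R,4R)-4-(tert-butyldimethylsilyloxy)-3,7-dimethyloct-6-en-1-ol, via alkylborane 28 (not isolated)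
Conditions: 9-borabicyclo[3.3.1]nonane (9-BBN), THF, 0 → 23 °C; NaOH, H2O2, 0 °C
Reagents that add atoms: hydrogen peroxide, OO
Why: Hydroboration–oxidation in which 9-BBN adds only to the monosubstituted alkene, boron at the terminal carbon, and leaves the trisubstituted alkene.

Step 17
Reactants: 29 (3R,4R)-4-(tert-butyldimethylsilyloxy)-3,7-dimethyloct-6-en-1-ol
Product: 30 tert-butyl{[(3R,4R)-1-iodo-3,7-dimethyloct-6-en-4-yl]oxy}dimethylsilane
Conditions: I2, PPh3, imidazole, CH2Cl2, 0 → 23 °C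
Reagents that add atoms: iodine, II
Why: Appel-type iodination of the primary alcohol by SN2 on the alkoxyphosphonium ion.

Step 18
Reactants: 30 tert-butyl{[(3R,4R)-1-iodo-3,7-dimethyloct-6-en-4-yl]oxy}dimethylsilane
Product: 31 [(3R,4R)-4-(tert-butyldimethylsilyloxy)-3,7-dimethyloct-6-en-1-yl]triphenylphosphonium iodide
Conditions: PPh3, iPr2NEt (cat.), MeCN, 80 °C
Reagents that add atoms: triphenylphosphine, c1ccc(cc1)P(c1ccccc1)c1ccccc1
Why: Quaternisation of PPh3 by the primary iodide (SN2) gives the phosphonium salt.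

Step 19
Reactants: 31 [(3R,4R)-4-(tert-butyldimethylsilyloxy)-3,7-dimethyloct-6-en-1-yl]triphenylphosphonium iodide; 20 (2R,3R,6R)-3-[(4-methoxybenzyl)oxy]-2-methyl-6-(triethylsilyloxy)-2,3,6,7-tetrahydrooxepine-2-carbaldehyde
Product: 33 (2S,3R,6R)-2-[(1Z,4R,5R)-5-(tert-butyldimethylsilyloxy)-4,8-dimethylnona-1,7-dien-1-yl]-3-[(4-methoxybenzyl)oxy]-2-methyl-6-(triethylsilyloxy)-2,3,6,7-tetrahydrooxepine, via phosphorus ylide 32 (not isolated)
Conditions: NaN(SiMe3)2, THF, −78 → 0 °C; then 20, −78 → 23 °C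
Reagents that add atoms: none
Why: Wittig olefination of the non-enolisable aldehyde with the non-stabilised ylide should give mainly the Z alkene, whose geometry is of no consequence because the bond is saturated in step 20.

Step 20
Reactants: 33 (2S,3R,6R)-2-[(1Z,4R,5R)-5-(tert-butyldimethylsilyloxy)-4,8-dimethylnona-1,7-dien-1-yl]-3-[(4-methoxybenzyl)oxy]-2-methyl-6-(triethylsilyloxy)-2,3,6,7-tetrahydrooxepine
Product: 34 (2S,3R,6R)-2-[(4R,5R)-5-(tert-butyldimethylsilyloxy)-4,8-dimethylnon-7-en-1-yl]-3-[(4-methoxybenzyl)oxy]-2-methyl-6-(triethylsilyloxy)oxepane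
Conditions: 2-O2NC6H4SO2NHNH2, Et3N, CH2Cl2, 23 °C (in portions)
Reagents that add atoms: none
Why: Diimide reduction, a concerted syn transfer of H2 that is fast for the cis ring alkene and the cis-disubstituted C1'=C2' bond and slow for the trisubstituted C7'=C8' bond, and that leaves benzyl-type and silyl ethers alone.

Step 21
Reactants: 34 (2S,3R,6R)-2-[(4R,5R)-5-(tert-butyldimethylsilyloxy)-4,8-dimethylnon-7-en-1-yl]-3-[(4-methoxybenzyl)oxy]-2-methyl-6-(triethylsilyloxy)oxepane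
Product: 35 (3R,6R,7S)-7-[(4R,5R)-5-(tert-butyldimethylsilyloxy)-4,8-dimethylnon-7-en-1-yl]-6-[(4-methoxybenzyl)oxy]-7-methyloxepan-3-ol
Conditions: PPTS, MeOH/CH2Cl2, 0 °C
Reagents that add atoms: none
Why: Mild acid-catalysed methanolysis removes the secondary TES ether selectively; the bulkier TBS ether and the PMB ether survive.

Step 22
Reactants: 35 (3R,6R,7S)-7-[(4R,5R)-5-(tert-butyldimethylsilyloxy)-4,8-dimethylnon-7-en-1-yl]-6-[(4-methoxybenzyl)oxy]-7-methyloxepan-3-ol
Product: 36 (6R,7S)-7-[(4R,5R)-5-(tert-butyldimethylsilyloxy)-4,8-dimethylnon-7-en-1-yl]-6-[(4-methoxybenzyl)oxy]-7-methyloxepan-3-one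
Conditions: Dess–Martin periodinane, NaHCO3, CH2Cl2, 23 °C
Reagents that add atoms: none
Why: Dess–Martin oxidation of the secondary alcohol to the oxepan-3-one, which removes the free C6 stereocentre.

Step 23
Reactants: 36 (6R,7S)-7-[(4R,5R)-5-(tert-butyldimethylsilyloxy)-4,8-dimethylnon-7-en-1-yl]-6-[(4-methoxybenzyl)oxy]-7-methyloxepan-3-one; 37 triethyl phosphonoacetate
Product: 39 ethyl (2E)-2-{(6R,7S)-7-[(4R,5R)-5-(tert-butyldimethylsilyloxy)-4,8-dimethylnon-7-en-1-yl]-6-[(4-methoxybenzyl)oxy]-7-methyloxepan-3-ylidene}acetate, via sodium phosphonate anion 38 (not isolated)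
Conditions: 37, NaH, THF, 0 °C; then 36, 0 → 23 °C
Reagents that add atoms: none
Why: Horner–Wadsworth–Emmons olefination, in which the E isomer (ester cis to C5, away from the allylic ring oxygen on C7) is expected to predominate and is separated from any Z isomer by chromatography.

Step 24
Reactants: 39 ethyl (2E)-2-{(6R,7S)-7-[(4R,5R)-5-(tert-butyldimethylsilyloxy)-4,8-dimethylnon-7-en-1-yl]-6-[(4-methoxybenzyl)oxy]-7-methyloxepan-3-ylidene}acetate
Product: 40 ethyl (2E)-2-{(6R,7S)-7-[(4R,5R)-5-(tert-butyldimethylsilyloxy)-4,8-dimethylnon-7-en-1-yl]-6-hydroxy-7-methyloxepan-3-ylidene}acetate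
Conditions: DDQ, CH2Cl2/pH 7 buffer, 0 → 23 °C
Reagents that add atoms: none
Why: Oxidative cleavage of the PMB ether by DDQ (hydride abstraction, then hydrolysis of the oxocarbenium ion); enoate, isolated alkene and TBS ether are inert.

Step 25
Reactants: 40 ethyl (2E)-2-{(6R,7S)-7-[(4R,5R)-5-(tert-butyldimethylsilyloxy)-4,8-dimethylnon-7-en-1-yl]-6-hydroxy-7-methyloxepan-3-ylidene}acetate
Product: 41 (2S,3R,6E)-2-[(4R,5R)-5-(tert-butyldimethylsilyloxy)-4,8-dimethylnon-7-en-1-yl]-6-(2-hydroxyethylidene)-2-methyloxepan-3-ol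
Conditions: iBu2AlH, CH2Cl2, −78 → 0 °C; aq. potassium sodium tartrate
Reagents that add atoms: none
Why: 1,2-Reduction of the enoate by iBu2AlH gives the allylic alcohol without touching either trisubstituted alkene.

Step 26
Reactants: 41 (2S,3R,6E)-2-[(4R,5R)-5-(tert-butyldimethylsilyloxy)-4,8-dimethylnon-7-en-1-yl]-6-(2-hydroxyethylidene)-2-methyloxepan-3-ol
Product: 42 (2E)-2-{(6R,7S)-6-acetoxy-7-[(4R,5R)-5-(tert-butyldimethylsilyloxy)-4,8-dimethylnon-7-en-1-yl]-7-methyloxepan-3-ylidene}ethyl acetate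
Conditions: Ac2O, pyridine, DMAP (cat.), CH2Cl2, 23 °C
Reagents that add atoms: acetic anhydride, CC(=O)OC(C)=O
Why: DMAP-catalysed acetylation of the primary allylic and the hindered secondary hydroxyl groups.

Step 27
Reactants: 42 (2E)-2-{(6R,7S)-6-acetoxy-7-[(4R,5R)-5-(tert-butyldimethylsilyloxy)-4,8-dimethylnon-7-en-1-yl]-7-methyloxepan-3-ylidene}ethyl acetate
Product: 43 (2E)-2-{(6R,7S)-6-acetoxy-7-[(4R,5R)-5-hydroxy-4,8-dimethylnon-7-en-1-yl]-7-methyloxepan-3-ylidene}ethyl acetate (CNP0194639.1)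
Conditions: HF·pyridine, pyridine, THF, 0 → 23 °C
Reagents that add atoms: none
Why: Fluoride-mediated cleavage of the TBS ether under buffered conditions that leave both acetates and the alkenes intact.

**Compound list**

1 | [(4S)-2,2-dimethyl-1,3-dioxolan-4-yl]methanol ((S)-solketal) | CC1(C)OC[C@H](CO)O1 | starting material
2 | ethyl (2S)-2-[(trifluoromethylsulfonyl)oxy]propanoate | C[C@H](OS(=O)(=O)C(F)(F)F)C(=O)OCC | starting material
3 | ethyl (2R)-2-{[(4S)-2,2-dimethyl-1,3-dioxolan-4-yl]methoxy}propanoate | C[C@@H](OC[C@H]1COC(C)(C)O1)C(=O)OCC | intermediate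
4 | ethyl (2R)-2-[(2R)-2,3-dihydroxypropoxy]propanoate | C[C@@H](OC[C@H](O)CO)C(=O)OCC | intermediate
5 | ethyl (2R)-2-{[(2S)-2,3-bis(triethylsilyloxy)propyl]oxy}propanoate | C[C@@H](OC[C@H](O[Si](CC)(CC)CC)CO[Si](CC)(CC)CC)C(=O)OCC | intermediate
6 | ethyl (2R)-2-{[(2S)-3-oxo-2-(triethylsilyloxy)propyl]oxy}propanoate | C[C@@H](OC[C@H](O[Si](CC)(CC)CC)C=O)C(=O)OCC | intermediate
7 | 4-methoxybenzyl alcohol | COc1ccc(CO)cc1 | starting material
8 | trichloroethylene | ClC=C(Cl)Cl | starting material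
9 | 1-({[(E)-1,2-dichloroethenyl]oxy}methyl)-4-methoxybenzene | COc1ccc(CO/C(Cl)=C\Cl)cc1 | intermediate
10 | lithium [(4-methoxybenzyl)oxy]acetylide | [Li]C#COCc1ccc(OC)cc1 | intermediate
11 | ethyl (2R)-2-{[(2S,3R)-3-hydroxy-5-[(4-methoxybenzyl)oxy]-2-(triethylsilyloxy)pent-4-yn-1-yl]oxy}propanoate | C[C@@H](OC[C@H](O[Si](CC)(CC)CC)[C@H](O)C#COCc1ccc(OC)cc1)C(=O)OCC | intermediate
12 | ethyl (2R)-2-{[(2S,3R,4Z)-3-hydroxy-5-[(4-methoxybenzyl)oxy]-2-(triethylsilyloxy)pent-4-en-1-yl]oxy}propanoate | C[C@@H](OC[C@H](O[Si](CC)(CC)CC)[C@H](O)/C=C\OCc1ccc(OC)cc1)C(=O)OCC | intermediate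
13 | lithium (2R)-2-{[(2S,3R,4Z)-3-hydroxy-5-[(4-methoxybenzyl)oxy]-2-(triethylsilyloxy)pent-4-en-1-yl]oxy}propanoate | C[C@@H](OC[C@H](O[Si](CC)(CC)CC)[C@H](O)/C=C\OCc1ccc(OC)cc1)C(=O)[O-].[Li+] | intermediate
14 | mixed anhydride of the acid of 13 with 2,4,6-trichlorobenzoic acid | C[C@@H](OC[C@H](O[Si](CC)(CC)CC)[C@H](O)/C=C\OCc1ccc(OC)cc1)C(=O)OC(=O)c1c(Cl)cc(Cl)cc1Cl | intermediate
15 | (3R,6S,7R)-7-{(Z)-2-[(4-methoxybenzyl)oxy]ethenyl}-3-methyl-6-(triethylsilyloxy)-1,4-dioxepan-2-one | O=C1[C@@H](C)OC[C@H](O[Si](CC)(CC)CC)[C@@H](/C=C\OCc2ccc(OC)cc2)O1 | intermediate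
16 | (6S,7R)-7-{(Z)-2-[(4-methoxybenzyl)oxy]ethenyl}-3-methyl-6-(triethylsilyloxy)-2-(trimethylsilyloxy)-6,7-dihydro-5H-1,4-dioxepine | C[Si](C)(C)OC1=C(C)OC[C@H](O[Si](CC)(CC)CC)[C@@H](/C=C\OCc2ccc(OC)cc2)O1 | intermediate
17 | trimethylsilyl (2R,3R,6R)-3-[(4-methoxybenzyl)oxy]-2-methyl-6-(triethylsilyloxy)-2,3,6,7-tetrahydrooxepine-2-carboxylate | C[Si](C)(C)OC(=O)[C@]1(C)OC[C@H](O[Si](CC)(CC)CC)C=C[C@H]1OCc2ccc(OC)cc2 | intermediate
18 | (2R,3R,6R)-3-[(4-methoxybenzyl)oxy]-2-methyl-6-(triethylsilyloxy)-2,3,6,7-tetrahydrooxepine-2-carboxylic acid | OC(=O)[C@]1(C)OC[C@H](O[Si](CC)(CC)CC)C=C[C@H]1OCc2ccc(OC)cc2 | intermediate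
19 | [(2S,3R,6R)-3-[(4-methoxybenzyl)oxy]-2-methyl-6-(triethylsilyloxy)-2,3,6,7-tetrahydrooxepin-2-yl]methanol | OC[C@]1(C)OC[C@H](O[Si](CC)(CC)CC)C=C[C@H]1OCc2ccc(OC)cc2 | intermediate
20 | (2R,3R,6R)-3-[(4-methoxybenzyl)oxy]-2-methyl-6-(triethylsilyloxy)-2,3,6,7-tetrahydrooxepine-2-carbaldehyde | O=C[C@]1(C)OC[C@H](O[Si](CC)(CC)CC)C=C[C@H]1OCc2ccc(OC)cc2 | intermediate
21 | 4-methylpent-3-en-1-ol | CC(C)=CCCO | starting material
22 | 4-methylpent-3-enal | CC(C)=CCC=O | intermediate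
23 | (Z)-but-2-ene | C/C=C\C | starting material
24 | [(Z)-but-2-en-1-yl]bis(isopinocampheyl)borane, Ipc groups from (+)-α-pinene | C/C=C\CB([C@H]1[C@H](C)[C@H]2C[C@@H](C1)C2(C)C)[C@H]1[C@H](C)[C@H]2C[C@@H](C1)C2(C)C | intermediate
25 | (3R,4R)-3,7-dimethylocta-1,6-dien-4-yl bis(isopinocampheyl)borinate | C=C[C@@H](C)[C@H](OB([C@H]1[C@H](C)[C@H]2C[C@@H](C1)C2(C)C)[C@H]1[C@H](C)[C@H]2C[C@@H](C1)C2(C)C)CC=C(C)C | intermediate
26 | (3R,4R)-3,7-dimethylocta-1,6-dien-4-ol | C=C[C@@H](C)[C@H](O)CC=C(C)C | intermediate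
27 | tert-butyl{[(3R,4R)-3,7-dimethylocta-1,6-dien-4-yl]oxy}dimethylsilane | C=C[C@@H](C)[C@H](O[Si](C)(C)C(C)(C)C)CC=C(C)C | intermediate
28 | 9-[(3R,4R)-4-(tert-butyldimethylsilyloxy)-3,7-dimethyloct-6-en-1-yl]-9-borabicyclo[3.3.1]nonane | C1CCC2CCCC1B2CC[C@@H](C)[C@H](O[Si](C)(C)C(C)(C)C)CC=C(C)C | intermediate
29 | (3R,4R)-4-(tert-butyldimethylsilyloxy)-3,7-dimethyloct-6-en-1-ol | OCC[C@@H](C)[C@H](O[Si](C)(C)C(C)(C)C)CC=C(C)C | intermediate
30 | tert-butyl{[(3R,4R)-1-iodo-3,7-dimethyloct-6-en-4-yl]oxy}dimethylsilane | ICC[C@@H](C)[C@H](O[Si](C)(C)C(C)(C)C)CC=C(C)C | intermediate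
31 | [(3R,4R)-4-(tert-butyldimethylsilyloxy)-3,7-dimethyloct-6-en-1-yl]triphenylphosphonium iodide | [I-].CC(C)=CC[C@@H](O[Si](C)(C)C(C)(C)C)[C@H](C)CC[P+](c1ccccc1)(c1ccccc1)c1ccccc1 | intermediate
32 | [(3R,4R)-4-(tert-butyldimethylsilyloxy)-3,7-dimethyloct-6-en-1-ylidene]triphenylphosphorane | CC(C)=CC[C@@H](O[Si](C)(C)C(C)(C)C)[C@H](C)CC=P(c1ccccc1)(c1ccccc1)c1ccccc1 | intermediate
33 | (2S,3R,6R)-2-[(1Z,4R,5R)-5-(tert-butyldimethylsilyloxy)-4,8-dimethylnona-1,7-dien-1-yl]-3-[(4-methoxybenzyl)oxy]-2-methyl-6-(triethylsilyloxy)-2,3,6,7-tetrahydrooxepine | CC(C)=CC[C@@H](O[Si](C)(C)C(C)(C)C)[C@H](C)C/C=C\[C@]1(C)OC[C@H](O[Si](CC)(CC)CC)C=C[C@H]1OCc2ccc(OC)cc2 | intermediate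
34 | (2S,3R,6R)-2-[(4R,5R)-5-(tert-butyldimethylsilyloxy)-4,8-dimethylnon-7-en-1-yl]-3-[(4-methoxybenzyl)oxy]-2-methyl-6-(triethylsilyloxy)oxepane | CC(C)=CC[C@@H](O[Si](C)(C)C(C)(C)C)[C@H](C)CCC[C@]1(C)OC[C@H](O[Si](CC)(CC)CC)CC[C@H]1OCc2ccc(OC)cc2 | intermediate
35 | (3R,6R,7S)-7-[(4R,5R)-5-(tert-butyldimethylsilyloxy)-4,8-dimethylnon-7-en-1-yl]-6-[(4-methoxybenzyl)oxy]-7-methyloxepan-3-ol | CC(C)=CC[C@@H](O[Si](C)(C)C(C)(C)C)[C@H](C)CCC[C@]1(C)OC[C@H](O)CC[C@H]1OCc2ccc(OC)cc2 | intermediate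
36 | (6R,7S)-7-[(4R,5R)-5-(tert-butyldimethylsilyloxy)-4,8-dimethylnon-7-en-1-yl]-6-[(4-methoxybenzyl)oxy]-7-methyloxepan-3-one | CC(C)=CC[C@@H](O[Si](C)(C)C(C)(C)C)[C@H](C)CCC[C@]1(C)OCC(=O)CC[C@H]1OCc2ccc(OC)cc2 | intermediate
37 | triethyl phosphonoacetate | CCOC(=O)CP(=O)(OCC)OCC | starting material
38 | sodium salt of the carbanion of triethyl phosphonoacetate | [Na+].CCOC(=O)[CH-]P(=O)(OCC)OCC | intermediate
39 | ethyl (2E)-2-{(6R,7S)-7-[(4R,5R)-5-(tert-butyldimethylsilyloxy)-4,8-dimethylnon-7-en-1-yl]-6-[(4-methoxybenzyl)oxy]-7-methyloxepan-3-ylidene}acetate | CC(C)=CC[C@@H](O[Si](C)(C)C(C)(C)C)[C@H](C)CCC[C@]1(C)OC/C(=C/C(=O)OCC)CC[C@H]1OCc2ccc(OC)cc2 | intermediate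
40 | ethyl (2E)-2-{(6R,7S)-7-[(4R,5R)-5-(tert-butyldimethylsilyloxy)-4,8-dimethylnon-7-en-1-yl]-6-hydroxy-7-methyloxepan-3-ylidene}acetate | CC(C)=CC[C@@H](O[Si](C)(C)C(C)(C)C)[C@H](C)CCC[C@]1(C)OC/C(=C/C(=O)OCC)CC[C@H]1O | intermediate
41 | (2S,3R,6E)-2-[(4R,5R)-5-(tert-butyldimethylsilyloxy)-4,8-dimethylnon-7-en-1-yl]-6-(2-hydroxyethylidene)-2-methyloxepan-3-ol | CC(C)=CC[C@@H](O[Si](C)(C)C(C)(C)C)[C@H](C)CCC[C@]1(C)OC/C(=C/CO)CC[C@H]1O | intermediate
42 | (2E)-2-{(6R,7S)-6-acetoxy-7-[(4R,5R)-5-(tert-butyldimethylsilyloxy)-4,8-dimethylnon-7-en-1-yl]-7-methyloxepan-3-ylidene}ethyl acetate | CC(C)=CC[C@@H](O[Si](C)(C)C(C)(C)C)[C@H](C)CCC[C@]1(C)OC/C(=C/COC(C)=O)CC[C@H]1OC(C)=O | intermediate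
43 | (2E)-2-{(6R,7S)-6-acetoxy-7-[(4R,5R)-5-hydroxy-4,8-dimethylnon-7-en-1-yl]-7-methyloxepan-3-ylidene}ethyl acetate | CC(C)=CC[C@@H](O)[C@H](C)CCC[C@]1(C)OC/C(=C/COC(C)=O)CC[C@H]1OC(C)=O | target

**Step count**

Total: 27 steps. Longest linear sequence: 20 steps (steps 1–4, 6–12, 19–27).

**Steps most likely to fail**

Step 10. What may go wrong: 1,3-allylic strain between the Z-alkoxy group and C6 in the bridged boat slows the shift, so that the ketene acetal is hydrolysed back to the lactone or the vinylogous acylal ionises before the C–C bond forms. Fallback: the same [3,3] bond construction through an open-chain chair, with the ring closed afterwards by metathesis. It sets out from aldehyde 6 and acetylide 10 (made from 9) and comes back at acid 18.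
- Wittig methylenation of 6 (Ph3P=CH2, THF, −78 → 0 °C) gives ethyl (2R)-2-{[(2R)-2-(triethylsilyloxy)but-3-en-1-yl]oxy}propanoate F1, and saponification as in step 8 gives its lithium carboxylate F2.
- Acetylide 10 is added to acetaldehyde to give racemic 4-[(4-methoxybenzyl)oxy]but-3-yn-2-ol F3, and semihydrogenation as in step 7 gives racemic (3Z)-4-[(4-methoxybenzyl)oxy]but-3-en-2-ol F4.
- Lipase-catalysed acetylation (Candida antarctica lipase B, vinyl acetate) should convert the R enantiomer into (2R,3Z)-4-[(4-methoxybenzyl)oxy]but-3-en-2-yl acetate F5, and methanolysis (K2CO3, MeOH) frees (2R,3Z)-4-[(4-methoxybenzyl)oxy]but-3-en-2-ol F6.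
- Esterification of F2 with F6 through the 2,4,6-trichlorobenzoyl mixed anhydride (DMAP, toluene) gives the allylic ester F7.
- The chelated lithium enolate of F7 is silylated and should rearrange through a chair (Ireland–Claisen rearrangement of an α-alkoxy ester; LiN(SiMe3)2, Me3SiCl/Et3N, THF, −78 → 23 °C) to (2R,3R,4E)-3-[(4-methoxybenzyl)oxy]-2-methyl-2-{[(2R)-2-(triethylsilyloxy)but-3-en-1-yl]oxy}hex-4-enoic acid F8. The opposite ketene-acetal geometry and the chair in place of the boat together give the same C2 and C3 configuration.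
- Ring-closing metathesis (RuCl2(=CHPh)(H2IMes)(PCy3), second-generation Grubbs catalyst, CH2Cl2, 40 °C) closes C4=C5 with loss of propene and gives 18.

Step 20. What may go wrong: diimide discriminates too little between the hindered cis C1'=C2' bond next to the quaternary C2 and the trisubstituted C7'=C8' bond, so that driving the reduction to completion also saturates the prenyl terminus. Fallback: join the side chain through an sp3 carbanion and remove the resulting hydroxyl group, so that no alkene has to be reduced beside the prenyl group. It sets out from alcohol 19 and iodide 30 and comes back at 34.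
- Diimide reduction of 19 (conditions of step 20; only one alkene is present) gives [(2S,3R,6R)-3-[(4-methoxybenzyl)oxy]-2-methyl-6-(triethylsilyloxy)oxepan-2-yl]methanol F9, and Dess–Martin oxidation gives (2R,3R,6R)-3-[(4-methoxybenzyl)oxy]-2-methyl-6-(triethylsilyloxy)oxepane-2-carbaldehyde F10.
- Iodide 30 is converted (t-BuLi, Et2O, −78 °C) into [(3R,4R)-4-(tert-butyldimethylsilyloxy)-3,7-dimethyloct-6-en-1-yl]lithium F11, which adds to F10 to give the C1' carbinol F12 as a mixture of C1' epimers.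
- Xanthate formation (NaH, CS2, MeI) gives the S-methyl dithiocarbonate F13, and Barton–McCombie deoxygenation (Bu3SnH, AIBN, toluene, 80 °C) removes the C1' oxygen and gives 34.

Step 23. What may go wrong: the two α-methylene groups of ketone 36 differ only by the ring oxygen, so the olefination shows poor geometric selectivity and much Z isomer (ester cis to C7) forms. Fallback: deliver the phosphonate from the C3 oxygen, so that the alkene geometry is enforced by a tether. It sets out from 34 and comes back at diol 41.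
- DDQ removes the PMB group first and gives (2S,3R,6R)-2-[(4R,5R)-5-(tert-butyldimethylsilyloxy)-4,8-dimethylnon-7-en-1-yl]-2-methyl-6-(triethylsilyloxy)oxepan-3-ol F14; esterification with diethylphosphonoacetic acid (DCC, DMAP) gives the C3 diethylphosphonoacetate F15.
- TES removal (PPTS, MeOH) gives the C6 alcohol F16, and Dess–Martin oxidation gives the keto phosphonate F17.
- Intramolecular Horner–Wadsworth–Emmons reaction (LiCl, iPr2NEt, MeCN, high dilution) can close only the bridged enoate lactone F18, in which the carbonyl carbon is cis to C5, because the three-atom O–C(=O)–CH bridge from C3 cannot span to the C7 side; this is the E geometry of the target. The bridgehead alkene makes this lactone strained, and the closure is the uncertain point of this fallback.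
- Reduction with iBu2AlH opens the lactone to the allylic alcohol and the C3 alcohol and gives 41.

**Further compounds**

F1 | step 10 | ethyl (2R)-2-{[(2R)-2-(triethylsilyloxy)but-3-en-1-yl]oxy}propanoate | C[C@@H](OC[C@H](O[Si](CC)(CC)CC)C=C)C(=O)OCC
F2 | step 10 | lithium (2R)-2-{[(2R)-2-(triethylsilyloxy)but-3-en-1-yl]oxy}propanoate | C[C@@H](OC[C@H](O[Si](CC)(CC)CC)C=C)C(=O)[O-].[Li+]
F3 | step 10 | racemic 4-[(4-methoxybenzyl)oxy]but-3-yn-2-ol | CC(O)C#COCc1ccc(OC)cc1
F4 | step 10 | racemic (3Z)-4-[(4-methoxybenzyl)oxy]but-3-en-2-ol | CC(O)/C=C\OCc1ccc(OC)cc1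
F5 | step 10 | (2R,3Z)-4-[(4-methoxybenzyl)oxy]but-3-en-2-yl acetate | C[C@@H](OC(C)=O)/C=C\OCc1ccc(OC)cc1
F6 | step 10 | (2R,3Z)-4-[(4-methoxybenzyl)oxy]but-3-en-2-ol | C[C@@H](O)/C=C\OCc1ccc(OC)cc1
F7 | step 10 | (2R,3Z)-4-[(4-methoxybenzyl)oxy]but-3-en-2-yl (2R)-2-{[(2R)-2-(triethylsilyloxy)but-3-en-1-yl]oxy}propanoate | C[C@@H](OC[C@H](O[Si](CC)(CC)CC)C=C)C(=O)O[C@H](C)/C=C\OCc1ccc(OC)cc1
F8 | step 10 | (2R,3R,4E)-3-[(4-methoxybenzyl)oxy]-2-methyl-2-{[(2R)-2-(triethylsilyloxy)but-3-en-1-yl]oxy}hex-4-enoic acid | OC(=O)[C@](C)(OC[C@H](O[Si](CC)(CC)CC)C=C)[C@H](OCc1ccc(OC)cc1)/C=C/C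
F9 | step 20 | [(2S,3R,6R)-3-[(4-methoxybenzyl)oxy]-2-methyl-6-(triethylsilyloxy)oxepan-2-yl]methanol | OC[C@]1(C)OC[C@H](O[Si](CC)(CC)CC)CC[C@H]1OCc2ccc(OC)cc2
F10 | step 20 | (2R,3R,6R)-3-[(4-methoxybenzyl)oxy]-2-methyl-6-(triethylsilyloxy)oxepane-2-carbaldehyde | O=C[C@]1(C)OC[C@H](O[Si](CC)(CC)CC)CC[C@H]1OCc2ccc(OC)cc2
F11 | step 20 | [(3R,4R)-4-(tert-butyldimethylsilyloxy)-3,7-dimethyloct-6-en-1-yl]lithium | [Li]CC[C@@H](C)[C@H](O[Si](C)(C)C(C)(C)C)CC=C(C)C
F12 | step 20 | (4R,5R)-5-(tert-butyldimethylsilyloxy)-1-[(2S,3R,6R)-3-[(4-methoxybenzyl)oxy]-2-methyl-6-(triethylsilyloxy)oxepan-2-yl]-4,8-dimethylnon-7-en-1-ol (C1 epimers) | CC(C)=CC[C@@H](O[Si](C)(C)C(C)(C)C)[C@H](C)CCC(O)[C@]1(C)OC[C@H](O[Si](CC)(CC)CC)CC[C@H]1OCc2ccc(OC)cc2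
F13 | step 20 | O-alkyl S-methyl dithiocarbonate of F12 | CC(C)=CC[C@@H](O[Si](C)(C)C(C)(C)C)[C@H](C)CCC(OC(=S)SC)[C@]1(C)OC[C@H](O[Si](CC)(CC)CC)CC[C@H]1OCc2ccc(OC)cc2
F14 | step 23 | (2S,3R,6R)-2-[(4R,5R)-5-(tert-butyldimethylsilyloxy)-4,8-dimethylnon-7-en-1-yl]-2-methyl-6-(triethylsilyloxy)oxepan-3-ol | CC(C)=CC[C@@H](O[Si](C)(C)C(C)(C)C)[C@H](C)CCC[C@]1(C)OC[C@H](O[Si](CC)(CC)CC)CC[C@H]1O
F15 | step 23 | (2S,3R,6R)-2-[(4R,5R)-5-(tert-butyldimethylsilyloxy)-4,8-dimethylnon-7-en-1-yl]-2-methyl-6-(triethylsilyloxy)oxepan-3-yl (diethoxyphosphoryl)acetate | CC(C)=CC[C@@H](O[Si](C)(C)C(C)(C)C)[C@H](C)CCC[C@]1(C)OC[C@H](O[Si](CC)(CC)CC)CC[C@H]1OC(=O)CP(=O)(OCC)OCC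
F16 | step 23 | (2S,3R,6R)-2-[(4R,5R)-5-(tert-butyldimethylsilyloxy)-4,8-dimethylnon-7-en-1-yl]-6-hydroxy-2-methyloxepan-3-yl (diethoxyphosphoryl)acetate | CC(C)=CC[C@@H](O[Si](C)(C)C(C)(C)C)[C@H](C)CCC[C@]1(C)OC[C@H](O)CC[C@H]1OC(=O)CP(=O)(OCC)OCC
F17 | step 23 | (2S,3R)-2-[(4R,5R)-5-(tert-butyldimethylsilyloxy)-4,8-dimethylnon-7-en-1-yl]-2-methyl-6-oxooxepan-3-yl (diethoxyphosphoryl)acetate | CC(C)=CC[C@@H](O[Si](C)(C)C(C)(C)C)[C@H](C)CCC[C@]1(C)OCC(=O)CC[C@H]1OC(=O)CP(=O)(OCC)OCC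
F18 | step 23 | bridged lactone joining the C3 oxygen to the (E)-configured C6 ylidene-acetate carbon (carbonyl cis to C5) | CC(C)=CC[C@@H](O[Si](C)(C)C(C)(C)C)[C@H](C)CCC[C@]1(C)OC/C2=C/C(=O)O[C@@H]1CC2
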